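(The earlier runs and the new flask are simulated with constants of no real substance, noise included.)

I had to say which of the flasks gamma, beta and eta, which differ in temperature, ends highest in product after 80 min, and at what level.

| flask | substrate | reagent | temperature | remark | time |
|---|---|---|---|---|---|
| east | 6.7 mM | 12 mM | 18 °C | run made earlier |  |
| south-west | 15 mM | 12 mM | 45 °C | run made earlier |  |
| north-east | 10 mM | 6 mM | 18 °C | run made earlier |  |
| gamma | 10 mM | 12.0 mM | 30 °C |  | 80 min |
| beta | 10 mM | 12.0 mM | 55 °C |  | 80 min |
| eta | 10 mM | 12.0 mM | 5 °C |  | 80 min |

| run | time / min | product / % | substrate / % |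
|---|---|---|---|
| east | 25.0 | 51.6 | 0 |
| east | 50.0 | 51.8 | 0 |
| east | 90.0 | 50.7 | 0 |
| east | 120 | 50.9 | 0.2 |
| east | 150 | 52.5 | 0 |
| south-west | 8.00 | 47.1 | 0.7 |
| south-west | 15.0 | 47.4 | 0.3 |
| south-west | 25.0 | 46.2 | 0 |
| south-west | 30.0 | 46.0 | 0 |
| south-west | 40.0 | 47.0 | 0.2 |
| north-east | 10.0 | 48.3 | 6.2 |
| north-east | 20.0 | 51.7 | 0.4 |
| north-east | 50.0 | 52.8 | 0.5 |
| north-east | 80.0 | 52.2 | 0 |
| north-east | 150 | 51.8 | 0.1 |

(scatter of a reading: 0.5 percentage points)

- the flask that comes out highest in amount of product, in percent of the substrate charged, or "all alike" when all lie within 1.5 percentage points (gamma / beta / eta / all alike)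
- product at the end, in percent of the substrate charged, gamma
- product at the end, in percent of the substrate charged, beta
- product at the end, in percent of the substrate charged, eta

- the analysis behind the earlier runs scatters by 0.5 percentage points, standard deviation

I went through the settings in turn to see which had to be known well. The charges came first. At 18 °C the east run levelled at 51.5% and the north-east run, from its second reading on, at 52.1%. They stood 0.60 percentage points apart, against a scatter of 0.5 points on one reading, so I dropped the charges.

Time came next. Substrate in the north-east run stood at 6.2% after 10.0 min, which, read as a first-order decay from that one reading, is a decay time of 3.60 min, so 80 min spans 22.2 decay times at that run's temperature and charges. But eta is colder than any run, so its margin stayed unread.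

Temperature remained: the south-west run at 45 °C levelled at 46.7%. I therefore carried one quantity, the plateau drop, meaning the points of product share (a selectivity) lost between 18 °C and 45 °C: 51.8% minus that level, or 5.1 points. Scaled linearly as a correction to the colder plateau, it gave me 49.6% for gamma, and by extrapolation 44.9% for beta and 54.3% for eta.

The forecast named eta, with 49.4% for gamma, 45% for beta and 54.6% for eta, holding that “temperature sets the split”. Its numbers come from its own reckoning and differ from mine.

The flasks gave 49.2% for gamma, 44.7% for beta and 53.5% for eta, so eta came out highest.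

    intermediate B ⇌ intermediate D (K = 1.34, k = 0.00969 /min, Ea = 81.0 kJ/mol, ΔH = 4.00 kJ/mol)
    reagent + intermediate A ⇌ intermediate B (K = 4000 /M, k = 3.17 /M/min, Ea = 54.0 kJ/mol, ΔH = 20.0 kJ/mol)
    substrate → intermediate A (k = 0.0224 /min, Ea = 95.0 kJ/mol)
    substrate → product (k = 0.0269 /min, Ea = 89.0 kJ/mol)
    reagent + intermediate B ⇌ intermediate C (K = 57.0 /M, k = 45.5 /M/min, Ea = 36.0 kJ/mol, ΔH = −6.00 kJ/mol)
    (constants at 5 °C)

Eta ran close to its time: its conversion of substrate at 80 min was 98.1%, and at 800 min its product stood at 54.6%. The drop of 5.1 points, scaled to eta, had given 54.3%, above the flask at 80 min and below the longer run. For the flask that repeats beta with 4.0 mM of substrate, the drop, which has no term for the charge, again gives 44.9%; the computed result is 44.7%.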